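**Retrosynthetic overview**

1. The bridge CH2 is traced back to a diaryl ketone. Ring A then carries the acyl carbon at C1, oxygen at C2 and C4 and the 2-arylethyl arm at C6, which is the 6-alkyl-2,4-dioxygenated (resorcylic) pattern of a folded polyketide chain; the route rests on this feature.
2. Ring A is the only ring constructed. Its C1–C6 bond is formed by intramolecular aldol addition of chain C2 onto the C7 carbonyl of a 1-aryl-nonane-1,3,5,7-tetraone, and loss of water and enolisation aromatise it.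
3. The tetraketone is cut at chain C4–C5 into the dianion of a ring B aroylacetone and a methyl 5-aryl-3-oxopentanoate; the latter comes from methyl acetoacetate dianion and a benzyl chloride.
4. Ring B is bought as 1-(4-bromo-2,6-difluorophenyl)ethanone. Two successive SNAr steps set OBn and OMe, and a B-alkyl Suzuki–Miyaura coupling with the styrene from O-benzylvanillin attaches the bibenzyl arm.
5. End game: methylation of the non-chelated para hydroxyl, reduction of the ketone to CH2 through the ortho-phenol carbonate, and hydrogenolysis of three benzyl ethers.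

Key step: step 9

Assumption: 1-(4-bromo-2,6-difluorophenyl)ethan-1-one and [4-(benzyloxy)-3-methoxyphenyl]methanol are taken as catalogue compounds, and enolates or dianions of numbered compounds are treated as forms of those compounds without numbers of their own.

Shorthand used in the step names: ArV = 4-(benzyloxy)-3-methoxyphenyl; ArB = 2-(benzyloxy)-4-[2-(ArV)ethyl]-6-methoxyphenyl. Full names and SMILES are in the compound list.

**Route**

Step 1
Reactants: 1 1-(4-bromo-2,6-difluorophenyl)ethan-1-one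
Product: 2 1-[2-(benzyloxy)-4-bromo-6-fluorophenyl]ethan-1-one
Conditions: BnOH (1.0 equiv), NaH (1.05 equiv), THF, 0 °C; added to 1 in THF, −10 °C → rt
Reagents that add atoms: benzyl alcohol, OCc1ccccc1
Why: SNAr of a fluoride ortho to the acetyl group, which should stop after one exchange because the first alkoxy group deactivates the ring, and fluoride should leave far faster than the para bromide.

Step 2
Reactants: 2 1-[2-(benzyloxy)-4-bromo-6-fluorophenyl]ethan-1-one
Product: 3 1-[2-(benzyloxy)-4-bromo-6-methoxyphenyl]ethan-1-one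
Conditions: NaOMe (3 equiv), MeOH/DMSO, 60 °C
Reagents that add atoms: sodium methoxide, [Na+].[O-]C
Why: Second SNAr at the remaining ortho fluoride, where the small methoxide in excess is expected to overcome the lower activation, so the two ring B oxygens are differentiated without a statistical alkylation.

Step 3
Reactants: 4 4-(benzyloxy)-3-methoxybenzaldehyde (O-benzylvanillin)
Product: 5 1-(benzyloxy)-4-ethenyl-2-methoxybenzene
Conditions: Ph3PCH3Br (1.2 equiv), KOtBu (1.2 equiv), THF, 0 °C → rt
Reagents that add atoms: methyltriphenylphosphonium bromide, C[P+](c1ccccc1)(c1ccccc1)c1ccccc1.[Br-]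
Why: Wittig methylenation of an unhindered aromatic aldehyde with the non-stabilised ylide.

Step 4
Reactants: 5 1-(benzyloxy)-4-ethenyl-2-methoxybenzene; 3 1-[2-(benzyloxy)-4-bromo-6-methoxyphenyl]ethan-1-one
Product: 7 1-(ArB)ethan-1-one, via B-alkyl-9-BBN adduct 6 (not isolated)
Conditions: 9-BBN (1.1 equiv), THF, 0 °C → rt; then 3, PdCl2(dppf) (3 mol %), K3PO4 (3 M aq., 3 equiv), THF/DMF, 60 °C
Reagents that add atoms: none
Why: Anti-Markovnikov hydroboration of the styrene followed by B-alkyl Suzuki–Miyaura coupling at an unhindered aryl bromide activated by the para acetyl group should give the saturated bibenzyl arm directly, with the ketone, the benzyl ethers and the methyl ethers untouched.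

Step 5
Reactants: 7 1-(ArB)ethan-1-one
Product: 8 1-(ArB)butane-1,3-dione
Conditions: NaH (3 equiv), EtOAc (5 equiv), THF, reflux; cold 1 M HCl
Reagents that add atoms: ethyl acetate, CCOC(C)=O
Why: Crossed Claisen condensation of the methyl ketone enolate with ethyl acetate, driven by formation of the stable diketonate, as is usual for 2,6-dialkoxyacetophenones.

Step 6
Reactants: 9 [4-(benzyloxy)-3-methoxyphenyl]methanol
Product: 10 1-(benzyloxy)-4-(chloromethyl)-2-methoxybenzene
Conditions: SOCl2 (1.2 equiv), CH2Cl2, 0 °C → rt; used crude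
Reagents that add atoms: thionyl chloride, O=S(Cl)Cl
Why: Chlorodehydroxylation of an electron-rich benzylic alcohol through its chlorosulfite, which the aryl benzyl ether tolerates.

Step 7
Reactants: 11 methyl 3-oxobutanoate (methyl acetoacetate); 10 1-(benzyloxy)-4-(chloromethyl)-2-methoxybenzene
Product: 12 methyl 5-(ArV)-3-oxopentanoate
Conditions: 11, NaH (1.1 equiv), THF, 0 °C; n-BuLi (1.05 equiv), 0 °C; then 10, 0 °C → rt; aq. NH4Cl
Reagents that add atoms: none
Why: γ-Alkylation of the acetoacetate dianion, whose terminal carbanion is the more nucleophilic site, by a reactive benzylic chloride.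

Step 8
Reactants: 8 1-(ArB)butane-1,3-dione; 12 methyl 5-(ArV)-3-oxopentanoate
Product: 13 1-(ArB)-9-(ArV)nonane-1,3,5,7-tetrone
Conditions: 8, LDA (LiN(iPr)2, 3.1 equiv), THF, −78 → 0 °C; lithium enolate of 12 (12, LDA 1.05 equiv, THF, −78 °C) added by cannula; 0 °C → rt; cold 1 M HCl; used crude
Reagents that add atoms: none
Why: Claisen-type acylation of the terminal carbanion of the 1,3-diketone dianion by the ester group of the β-keto ester enolate, a known way to 1,3,5,7-tetraketones, with the extra equivalent of base taking up the acidic proton of the product.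

Step 9
Reactants: 13 1-(ArB)-9-(ArV)nonane-1,3,5,7-tetrone
Product: 15 (ArB)[2-(2-(ArV)ethyl)-4,6-dihydroxyphenyl]methanone, via cyclic aldol adduct 14 (not isolated)
Conditions: KOH (1 M aq.), MeOH/THF, N2, 0 °C → rt; then 1 M HCl to pH 3
Reagents that add atoms: none
Why: Base converts 13 into its polyenolate, the C2 carbanion lying between the aroyl carbonyl and C3 adds to the C7 ketone to give aldol 14, and loss of water followed by enolisation of C3 and C5 should deliver the resorcinol ring. The closest known reaction type is the base-mediated aldol cyclisation of 1-aryl-1,3,5,7-tetraketones to 2,4-dihydroxy-6-alkylbenzophenones, the laboratory counterpart of polyketide aromatisation. Ring A is closed by a 6-exo-trig aldol (the enolate double bond may lie inside or outside the forming ring; both are allowed), which makes the bond between the bridge-bearing and the chain-bearing carbon. No stereocentre remains, since the two in 14 are erased on aromatisation. The step needs closure of C2 onto C7 in preference to closure of C6 onto the aroyl carbonyl and to O-cyclisation to pyranones. The first is secured by the two ortho alkoxy groups, which shield and twist the aroyl carbonyl while C7 is an unhindered dialkyl ketone, and the second by working in base; C8 is not doubly activated and should stay un-ionised.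

Step 10
Reactants: 15 (ArB)[2-(2-(ArV)ethyl)-4,6-dihydroxyphenyl]methanone
Product: 16 (ArB)[2-(2-(ArV)ethyl)-6-hydroxy-4-methoxyphenyl]methanone
Conditions: MeI (1.1 equiv), K2CO3 (1.2 equiv), acetone, rt → 40 °C
Reagents that add atoms: iodomethane, CI
Why: Williamson etherification should take place only at the para hydroxyl, because the ortho hydroxyl is held in a hydrogen bond to the ketone and is much less nucleophilic.

Step 11
Reactants: 16 (ArB)[2-(2-(ArV)ethyl)-6-hydroxy-4-methoxyphenyl]methanone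
Product: 19 2-[(ArB)methyl]-3-[2-(ArV)ethyl]-5-methoxyphenol, via aryl ethyl carbonate 17 (not isolated), via ortho-quinone methide 18 (not isolated)
Conditions: ClCO2Et (1.2 equiv), Et3N (1.3 equiv), THF, 0 °C; then NaBH4 (4 equiv), H2O, 0 °C → rt
Reagents that add atoms: none
Why: Reductive deoxygenation of an ortho-hydroxyaryl ketone through its ethyl carbonate: hydride reduction of the ketone, carbonate transfer to the benzylic oxygen and loss of ethyl carbonate give the ortho-quinone methide, which takes up a second hydride to leave the diarylmethane and the free phenol, and benzyl ethers are inert to NaBH4.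

Step 12
Reactants: 19 2-[(ArB)methyl]-3-[2-(ArV)ethyl]-5-methoxyphenol
Product: 20 2-({2-hydroxy-4-[2-(4-hydroxy-3-methoxyphenyl)ethyl]-6-methoxyphenyl}methyl)-3-[2-(4-hydroxy-3-methoxyphenyl)ethyl]-5-methoxyphenol (CNP0079001.0)
Conditions: H2 (1 atm), 10% Pd/C, EtOAc/MeOH, rt
Reagents that add atoms: none
Why: Catalytic hydrogenolysis of the three aryl benzyl ethers under neutral conditions, which should leave the methyl ethers and the acid-sensitive diarylmethane untouched.

**Compound list**

1 | 1-(4-bromo-2,6-difluorophenyl)ethan-1-one | CC(=O)c1c(F)cc(Br)cc1F | starting material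
2 | 1-[2-(benzyloxy)-4-bromo-6-fluorophenyl]ethan-1-one | CC(=O)c1c(F)cc(Br)cc1OCc1ccccc1 | intermediate
3 | 1-[2-(benzyloxy)-4-bromo-6-methoxyphenyl]ethan-1-one | CC(=O)c1c(OC)cc(Br)cc1OCc1ccccc1 | intermediate
4 | 4-(benzyloxy)-3-methoxybenzaldehyde (O-benzylvanillin) | O=Cc1ccc(OCc2ccccc2)c(OC)c1 | starting material
5 | 1-(benzyloxy)-4-ethenyl-2-methoxybenzene | C=Cc1ccc(OCc2ccccc2)c(OC)c1 | intermediate
6 | 9-{2-[4-(benzyloxy)-3-methoxyphenyl]ethyl}-9-borabicyclo[3.3.1]nonane (not isolated) | COc1cc(CCB2C3CCCC2CCC3)ccc1OCc1ccccc1 | intermediate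
7 | 1-{2-(benzyloxy)-4-[2-(4-(benzyloxy)-3-methoxyphenyl)ethyl]-6-methoxyphenyl}ethan-1-one | CC(=O)c1c(OCc2ccccc2)cc(CCc2ccc(OCc3ccccc3)c(OC)c2)cc1OC | intermediate
8 | 1-{2-(benzyloxy)-4-[2-(4-(benzyloxy)-3-methoxyphenyl)ethyl]-6-methoxyphenyl}butane-1,3-dione | CC(=O)CC(=O)c1c(OCc2ccccc2)cc(CCc2ccc(OCc3ccccc3)c(OC)c2)cc1OC | intermediate
9 | [4-(benzyloxy)-3-methoxyphenyl]methanol | OCc1ccc(OCc2ccccc2)c(OC)c1 | starting material
10 | 1-(benzyloxy)-4-(chloromethyl)-2-methoxybenzene | ClCc1ccc(OCc2ccccc2)c(OC)c1 | intermediate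
11 | methyl 3-oxobutanoate (methyl acetoacetate) | COC(=O)CC(C)=O | starting material
12 | methyl 5-[4-(benzyloxy)-3-methoxyphenyl]-3-oxopentanoate | COC(=O)CC(=O)CCc1ccc(OCc2ccccc2)c(OC)c1 | intermediate
13 | 1-{2-(benzyloxy)-4-[2-(4-(benzyloxy)-3-methoxyphenyl)ethyl]-6-methoxyphenyl}-9-[4-(benzyloxy)-3-methoxyphenyl]nonane-1,3,5,7-tetrone | O=C(CC(=O)CC(=O)CC(=O)CCc1ccc(OCc2ccccc2)c(OC)c1)c1c(OCc2ccccc2)cc(CCc2ccc(OCc3ccccc3)c(OC)c2)cc1OC | intermediate
14 | 4-{2-(benzyloxy)-4-[2-(4-(benzyloxy)-3-methoxyphenyl)ethyl]-6-methoxybenzoyl}-5-{2-[4-(benzyloxy)-3-methoxyphenyl]ethyl}-5-hydroxycyclohexane-1,3-dione (mixture of diastereomers, not isolated) | O=C1CC(=O)C(C(=O)c2c(OCc3ccccc3)cc(CCc3ccc(OCc4ccccc4)c(OC)c3)cc2OC)C(O)(CCc2ccc(OCc3ccccc3)c(OC)c2)C1 | intermediate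
15 | {2-(benzyloxy)-4-[2-(4-(benzyloxy)-3-methoxyphenyl)ethyl]-6-methoxyphenyl}{2-[2-(4-(benzyloxy)-3-methoxyphenyl)ethyl]-4,6-dihydroxyphenyl}methanone | O=C(c1c(O)cc(O)cc1CCc1ccc(OCc2ccccc2)c(OC)c1)c1c(OCc2ccccc2)cc(CCc2ccc(OCc3ccccc3)c(OC)c2)cc1OC | intermediate
16 | {2-(benzyloxy)-4-[2-(4-(benzyloxy)-3-methoxyphenyl)ethyl]-6-methoxyphenyl}{2-[2-(4-(benzyloxy)-3-methoxyphenyl)ethyl]-6-hydroxy-4-methoxyphenyl}methanone | COc1cc(O)c(C(=O)c2c(OCc3ccccc3)cc(CCc3ccc(OCc4ccccc4)c(OC)c3)cc2OC)c(CCc2ccc(OCc3ccccc3)c(OC)c2)c1 | intermediate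
17 | 2-{2-(benzyloxy)-4-[2-(4-(benzyloxy)-3-methoxyphenyl)ethyl]-6-methoxybenzoyl}-3-{2-[4-(benzyloxy)-3-methoxyphenyl]ethyl}-5-methoxyphenyl ethyl carbonate (not isolated) | CCOC(=O)Oc1cc(OC)cc(CCc2ccc(OCc3ccccc3)c(OC)c2)c1C(=O)c1c(OCc2ccccc2)cc(CCc2ccc(OCc3ccccc3)c(OC)c2)cc1OC | intermediate
18 | 6-({2-(benzyloxy)-4-[2-(4-(benzyloxy)-3-methoxyphenyl)ethyl]-6-methoxyphenyl}methylidene)-5-{2-[4-(benzyloxy)-3-methoxyphenyl]ethyl}-3-methoxycyclohexa-2,4-dien-1-one (ortho-quinone methide, alkene geometry undefined, not isolated) | COC1=CC(=O)C(=Cc2c(OCc3ccccc3)cc(CCc3ccc(OCc4ccccc4)c(OC)c3)cc2OC)C(CCc2ccc(OCc3ccccc3)c(OC)c2)=C1 | intermediate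
19 | 2-({2-(benzyloxy)-4-[2-(4-(benzyloxy)-3-methoxyphenyl)ethyl]-6-methoxyphenyl}methyl)-3-{2-[4-(benzyloxy)-3-methoxyphenyl]ethyl}-5-methoxyphenol | COc1cc(O)c(Cc2c(OCc3ccccc3)cc(CCc3ccc(OCc4ccccc4)c(OC)c3)cc2OC)c(CCc2ccc(OCc3ccccc3)c(OC)c2)c1 | intermediate
20 | 2-({2-hydroxy-4-[2-(4-hydroxy-3-methoxyphenyl)ethyl]-6-methoxyphenyl}methyl)-3-[2-(4-hydroxy-3-methoxyphenyl)ethyl]-5-methoxyphenol (CNP0079001.0, achiral) | COc1cc(O)c(Cc2c(O)cc(CCc3ccc(O)c(OC)c3)cc2OC)c(CCc2ccc(O)c(OC)c2)c1 | target

**Step count**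

Total: 12 steps. Longest linear sequence: 9 steps (steps 1, 2, 4, 5, 8, 9, 10, 11, 12, from compound 1).

**Steps most likely to fail**

Step 8. Proton transfer from the β-keto ester or from the newly formed, more acidic polyketone may quench the diketone dianion before acylation, and the free tetraketone may cyclise or cleave during the acidic work-up. The fallback builds the chain in two acylations with Weinreb amides. It sets out from 8 and 10. The dianion of 8 (LDA, 2.2 equiv, THF, 0 °C) is acetylated with N-methoxy-N-methylacetamide to give 1-{2-(benzyloxy)-4-[2-(4-(benzyloxy)-3-methoxyphenyl)ethyl]-6-methoxyphenyl}hexane-1,3,5-trione F1. In parallel, the lithium enolate of N-methoxy-N-methylacetamide (LDA, THF, −78 °C) is alkylated by chloride 10 to give 3-[4-(benzyloxy)-3-methoxyphenyl]-N-methoxy-N-methylpropanamide F2. The trianion of F1 (LDA, 3.2 equiv, THF, 0 °C) is then acylated at its terminal methyl by F2, whose chelated tetrahedral adduct should persist until the quench. The route is rejoined at 13.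

Step 9. Closure in the other aldol sense onto the aroyl carbonyl, O-cyclisation to a pyranone, or retro-Claisen scission of the chain by hydroxide may take the place of the desired closure. The fallback forms ring A at the dihydroresorcinol level by a Michael–Claisen annulation and dehydrogenates it afterwards. It sets out from 8 and 12. Reduction of 12 (NaBH4, MeOH, 0 °C) gives racemic methyl 5-[4-(benzyloxy)-3-methoxyphenyl]-3-hydroxypentanoate F3. Mesylation and elimination (MsCl, Et3N, CH2Cl2; then DBU) give methyl (E)-5-[4-(benzyloxy)-3-methoxyphenyl]pent-2-enoate F4. The sodium enolate of 8 (NaOMe, MeOH, reflux) adds through its central carbon to the β-carbon of F4, and the acetyl methyl then closes onto the ester to give 4-{2-(benzyloxy)-4-[2-(4-(benzyloxy)-3-methoxyphenyl)ethyl]-6-methoxybenzoyl}-5-{2-[4-(benzyloxy)-3-methoxyphenyl]ethyl}cyclohexane-1,3-dione F5 as a mixture of diastereomers. Dehydrogenation with DDQ (dioxane, rt → 60 °C) aromatises F5, and the route is rejoined at 15.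

Step 11. Borohydride may cleave the aryl carbonate faster than it attacks the ketone flanked by four ortho substituents, which would return 16 unreduced. The fallback separates carbonyl reduction from C–O cleavage and sets out from 16. LiAlH4 (THF, 0 °C → reflux) reduces the ketone to racemic 2-({2-(benzyloxy)-4-[2-(4-(benzyloxy)-3-methoxyphenyl)ethyl]-6-methoxyphenyl}(hydroxy)methyl)-3-{2-[4-(benzyloxy)-3-methoxyphenyl]ethyl}-5-methoxyphenol F6. Hydrogenolysis (H2, 10% Pd/C, EtOAc/MeOH, catalytic HCl) then cleaves the doubly benzylic C–OH bond together with the three benzyl ethers, so that compound 19 is bypassed and the route is rejoined at the target 20.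

**Further compounds**

F1 | step 8 | 1-{2-(benzyloxy)-4-[2-(4-(benzyloxy)-3-methoxyphenyl)ethyl]-6-methoxyphenyl}hexane-1,3,5-trione | CC(=O)CC(=O)CC(=O)c1c(OCc2ccccc2)cc(CCc2ccc(OCc3ccccc3)c(OC)c2)cc1OC
F2 | step 8 | 3-[4-(benzyloxy)-3-methoxyphenyl]-N-methoxy-N-methylpropanamide | CON(C)C(=O)CCc1ccc(OCc2ccccc2)c(OC)c1
F3 | step 9 | methyl 5-[4-(benzyloxy)-3-methoxyphenyl]-3-hydroxypentanoate (racemic) | COC(=O)CC(O)CCc1ccc(OCc2ccccc2)c(OC)c1
F4 | step 9 | methyl (E)-5-[4-(benzyloxy)-3-methoxyphenyl]pent-2-enoate | COC(=O)/C=C/CCc1ccc(OCc2ccccc2)c(OC)c1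
F5 | step 9 | 4-{2-(benzyloxy)-4-[2-(4-(benzyloxy)-3-methoxyphenyl)ethyl]-6-methoxybenzoyl}-5-{2-[4-(benzyloxy)-3-methoxyphenyl]ethyl}cyclohexane-1,3-dione (mixture of diastereomers) | O=C1CC(=O)C(C(=O)c2c(OCc3ccccc3)cc(CCc3ccc(OCc4ccccc4)c(OC)c3)cc2OC)C(CCc2ccc(OCc3ccccc3)c(OC)c2)C1
F6 | step 11 | 2-({2-(benzyloxy)-4-[2-(4-(benzyloxy)-3-methoxyphenyl)ethyl]-6-methoxyphenyl}(hydroxy)methyl)-3-{2-[4-(benzyloxy)-3-methoxyphenyl]ethyl}-5-methoxyphenol (racemic) | COc1cc(O)c(C(O)c2c(OCc3ccccc3)cc(CCc3ccc(OCc4ccccc4)c(OC)c3)cc2OC)c(CCc2ccc(OCc3ccccc3)c(OC)c2)c1
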